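**Direct plan and its weak points**

A direct plan would form the C7–C8 bond by an auxiliary-controlled boron syn-aldol between silyl-protected vanillin (A1) and an N-(aryloxyacetyl)oxazolidinone (A2) carrying the silylated sinapyl unit. It would then cleave the auxiliary from adduct A3 with a borohydride and desilylate with fluoride, after building both arenes from unsubstituted dihydroxybenzenes.
- The arene run-up (methylation, bromination, silylation, formylation for A1; directed metalation/oxidation, bromination, Suzuki coupling for the phenol of A2) would spend about ten steps on oxygenation patterns that are sold as commodity lignin monomers.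
- The aldol would set C7 and C8 only through a stoichiometric auxiliary that costs an acylation and a reductive cleavage, with C9 held at the acid level just to carry it and a hindered 2,6-dimethoxyphenoxy enolate as nucleophile.
- The two silylations would build nothing, and the last-step fluoride deprotection would free a p-hydroxybenzyl alcohol beside an aryl ether under basic conditions, where a quinone methide could scramble C7.

**Retrosynthetic overview of the new route**

- 12 ⇐ 11: one iBu2AlH reduction takes the C9 ester, the C9' cinnamate ester and the ring A pivalate together to the target, so there is no separate deprotection and no silyl group.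
- 11 ⇐ 10 (key): transfer hydrogenation with dynamic kinetic resolution forms the C7–H bond and sets C7–OH and C8–OAr together. It uses the fact that C8 lies between C7 (benzylic on ring A) and C9, so with both as carbonyls C8 epimerises freely.
- 10 ⇐ 7 + 9: the C8–O–C4' ether by SN2 of ethyl sinapate (ring B with C7'–C9') on a bromo keto ester (ring A with C7–C9). The C7–C8 bond is made earlier, without stereochemistry, by acylating a malonate.
- No ring is formed: rings A and B are bought as vanillic acid and sinapic acid with all oxygens in place, so the arene run-up, the auxiliary and the silyl steps do not arise.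

Key step: step 6

Assumption: the (S,S)-configured catalyst is taken to deliver hydride in the sense known for aryl alkyl ketones, which corresponds to (7R) here; if the sense were opposite, the (R,R)-catalyst would be used with no other change.

**Route**

Step 1
Reactants: 1 vanillic acid (4-hydroxy-3-methoxybenzoic acid)
Product: 2 3-methoxy-4-(pivaloyloxy)benzoic acid
Conditions: PivCl (1.1 equiv), NaOH (2.0 equiv), THF/H2O, 0 °C; then aq HCl
Reagents that add atoms: pivaloyl chloride CC(C)(C)C(=O)Cl
Why: Schotten–Baumann O-acylation, in which the phenoxide of the dianion is acylated and any mixed anhydride at the carboxylate hydrolyses on work-up; the pivalate is chosen because it resists carbonate, phenoxide and HCO2H/Et3N yet is cleaved by hydride in the last step.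

Step 2
Reactants: 2 3-methoxy-4-(pivaloyloxy)benzoic acid; 3 potassium ethyl malonate (potassium 3-ethoxy-3-oxopropanoate)
Product: 6 ethyl 3-[3-methoxy-4-(pivaloyloxy)phenyl]-3-oxopropanoate, via acyl imidazolide 4 (not isolated), via acylmalonic half ester 5 (not isolated)
Conditions: CDI (1.1 equiv), THF, rt; then 3 (1.5 equiv), MgCl2 (1.5 equiv), Et3N (1.5 equiv), MeCN, rt → 40 °C; aq HCl
Reagents that add atoms: none
Why: Masamune–Brooks homologation, in which the acyl imidazolide C-acylates the magnesium enolate of the malonate half-ester and the adduct loses CO2 on acidification; this forms the C7–C8 bond under near-neutral conditions that the aryl pivalate should survive, unlike a Claisen condensation with alkoxide.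

Step 3
Reactants: 6 ethyl 3-[3-methoxy-4-(pivaloyloxy)phenyl]-3-oxopropanoate
Product: 7 ethyl 2-bromo-3-[3-methoxy-4-(pivaloyloxy)phenyl]-3-oxopropanoate (racemic)
Conditions: NBS (1.0 equiv), Mg(ClO4)2 (10 mol %), EtOAc, 0 °C → rt
Reagents that add atoms: N-bromosuccinimide O=C1CCC(=O)N1Br
Why: Electrophilic α-bromination of the magnesium-activated enol of a 1,3-dicarbonyl compound, which is far more nucleophilic than the acyl- and acyloxy-deactivated ring A, with one equivalent of NBS to hold back the dibromide.

Step 4
Reactants: 8 sinapic acid ((E)-3-(4-hydroxy-3,5-dimethoxyphenyl)prop-2-enoic acid)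
Product: 9 ethyl sinapate (ethyl (E)-3-(4-hydroxy-3,5-dimethoxyphenyl)prop-2-enoate)
Conditions: EtOH, H2SO4 (cat.), reflux
Reagents that add atoms: ethanol CCO
Why: Fischer esterification, which leaves the phenol free and the E double bond untouched and puts C9' at the oxidation level that the final hydride step reduces.

Step 5
Reactants: 7 ethyl 2-bromo-3-[3-methoxy-4-(pivaloyloxy)phenyl]-3-oxopropanoate; 9 ethyl sinapate
Product: 10 ethyl 2-{4-[(E)-3-ethoxy-3-oxoprop-1-en-1-yl]-2,6-dimethoxyphenoxy}-3-[3-methoxy-4-(pivaloyloxy)phenyl]-3-oxopropanoate (racemic at C8)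
Conditions: K2CO3 (1.5 equiv), acetone, 0 °C → rt
Reagents that add atoms: none
Why: Williamson-type SN2 displacement by the sinapate phenoxide of a bromide activated by two flanking carbonyl groups, which forms the C8–O–C4' ether; O-alkylation is the only path because both ortho positions and the para position of ring B are substituted, and the new centre at C8 is deliberately left racemic and labile.

Step 6
Reactants: 10 racemic α-aryloxy-β-keto diester
Product: 11 ethyl (2S,3R)-2-{4-[(E)-3-ethoxy-3-oxoprop-1-en-1-yl]-2,6-dimethoxyphenoxy}-3-hydroxy-3-[3-methoxy-4-(pivaloyloxy)phenyl]propanoate (syn, threo)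
Conditions: RuCl[(S,S)-TsDPEN](p-cymene) (2 mol %), HCO2H/Et3N (5:2), CH2Cl2, 30 °C
Reagents that add atoms: none
Why: Noyori-type asymmetric transfer hydrogenation under dynamic kinetic resolution: the Ru–H/N–H complex of divalent ruthenium formed from the precatalyst and formate passes hydride to C7 and a proton to the carbonyl oxygen through a six-membered outer-sphere transition state, with loss of CO2. The closest known reaction type is the transfer hydrogenation of racemic α-alkoxy-β-keto esters with the same catalyst family, which gives syn α-alkoxy-β-hydroxy esters; no ring is closed. C7 is controlled by the catalyst: the aryl ketone is read through the CH/π contact between the η6-p-cymene and ring A, and the (S,S)-ligand should then give the (R) centre (the sense known for aryl alkyl ketones, with the descriptor reversed because C8 outranks the aryl group). C8 is controlled by the kinetic resolution: its hydrogen lies between the C7 ketone and the C9 ester and next to the aryloxy oxygen, so Et3N should interconvert the enantiomers of 10 much faster than either is reduced, and on the catalyst-preferred face only the (S)-epimer can adopt the polar Felkin–Anh arrangement (C8–OAr bond anti to the incoming hydride, C8–H beside its path), which leads to the syn (2S,3R) product. The step needs selectivity for C=O over C=C and esters, which the polarised Ru–H/N–H pair secures, since it should not add to the electron-rich cinnamate of ring B, the ethyl esters or the aryl pivalate. After reduction C8 is no longer flanked by a ketone and should keep its configuration.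

Step 7
Reactants: 11 syn hydroxy diester
Product: 12 (1R,2R)-1-(4-hydroxy-3-methoxyphenyl)-2-{4-[(E)-3-hydroxyprop-1-en-1-yl]-2,6-dimethoxyphenoxy}propane-1,3-diol (target; threo, 7R,8R)
Conditions: iBu2AlH (10 equiv), CH2Cl2/toluene, −78 → 0 °C; aq KNaC4H4O6
Reagents that add atoms: none
Why: Hydride reduction of all three acyl groups at once, in which iBu2AlH takes the C9 ester to CH2OH, the cinnamate to the allylic alcohol by 1,2-reduction without touching the C7'=C8' double bond, and the aryl pivalate to the free phenol; C7 and C8 are not involved (the descriptor at C8 changes from S to R only because C9 loses CIP priority).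

**Compound list**

1 | vanillic acid (4-hydroxy-3-methoxybenzoic acid) | COc1cc(C(=O)O)ccc1O | starting material
2 | 3-methoxy-4-(pivaloyloxy)benzoic acid | COc1cc(C(=O)O)ccc1OC(=O)C(C)(C)C | intermediate
3 | potassium ethyl malonate (potassium 3-ethoxy-3-oxopropanoate) | CCOC(=O)CC(=O)[O-].[K+] | starting material
4 | 4-(1H-imidazole-1-carbonyl)-2-methoxyphenyl pivalate (acyl imidazolide, not isolated) | COc1cc(C(=O)n2ccnc2)ccc1OC(=O)C(C)(C)C | intermediate
5 | 2-(ethoxycarbonyl)-3-[3-methoxy-4-(pivaloyloxy)phenyl]-3-oxopropanoic acid (present as its magnesium chelate, racemic, not isolated) | CCOC(=O)C(C(=O)O)C(=O)c1ccc(OC(=O)C(C)(C)C)c(OC)c1 | intermediate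
6 | ethyl 3-[3-methoxy-4-(pivaloyloxy)phenyl]-3-oxopropanoate | CCOC(=O)CC(=O)c1ccc(OC(=O)C(C)(C)C)c(OC)c1 | intermediate
7 | ethyl 2-bromo-3-[3-methoxy-4-(pivaloyloxy)phenyl]-3-oxopropanoate (racemic) | CCOC(=O)C(Br)C(=O)c1ccc(OC(=O)C(C)(C)C)c(OC)c1 | intermediate
8 | sinapic acid ((E)-3-(4-hydroxy-3,5-dimethoxyphenyl)prop-2-enoic acid) | COc1cc(/C=C/C(=O)O)cc(OC)c1O | starting material
9 | ethyl sinapate (ethyl (E)-3-(4-hydroxy-3,5-dimethoxyphenyl)prop-2-enoate) | CCOC(=O)/C=C/c1cc(OC)c(O)c(OC)c1 | intermediate
10 | ethyl 2-{4-[(E)-3-ethoxy-3-oxoprop-1-en-1-yl]-2,6-dimethoxyphenoxy}-3-[3-methoxy-4-(pivaloyloxy)phenyl]-3-oxopropanoate (racemic at C8) | COc1cc(C(=O)C(C(=O)OCC)Oc2c(OC)cc(/C=C/C(=O)OCC)cc2OC)ccc1OC(=O)C(C)(C)C | intermediate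
11 | ethyl (2S,3R)-2-{4-[(E)-3-ethoxy-3-oxoprop-1-en-1-yl]-2,6-dimethoxyphenoxy}-3-hydroxy-3-[3-methoxy-4-(pivaloyloxy)phenyl]propanoate | COc1cc([C@@H](O)[C@@H](C(=O)OCC)Oc2c(OC)cc(/C=C/C(=O)OCC)cc2OC)ccc1OC(=O)C(C)(C)C | intermediate
12 | (1R,2R)-1-(4-hydroxy-3-methoxyphenyl)-2-{4-[(E)-3-hydroxyprop-1-en-1-yl]-2,6-dimethoxyphenoxy}propane-1,3-diol (CNP0166461.2; threo, 7R,8R) | COc1cc([C@@H](O)[C@@H](CO)Oc2c(OC)cc(/C=C/CO)cc2OC)ccc1O | target

**Step count and risks**

Total step count: 7. Longest linear sequence: 6 (steps 1, 2, 3, 5, 6, 7).

Steps most likely to fail: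

1. Step 6 (key step). Hydride transfer to the mismatched C8 epimer may compete with C8 epimerisation, or the bulky 2,6-dimethoxyaryloxy group may disturb the facial preference of the catalyst, so that the diastereo- or enantioselectivity erodes. The fallback gives up catalyst control for a separation and sets out from 10. NaBH4 (THF/EtOH, −20 °C) would reduce only the ketone and give the hydroxy diester as the mixture of its four C7/C8 stereoisomers F2. Silica gel chromatography would remove the erythro pair, and chromatography of the threo pair on a chiral stationary phase (cellulose tris(3,5-dimethylphenylcarbamate)) would deliver the (2S,3R) isomer, which is 11, where the route is rejoined.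

2. Step 5. The hindered, electron-rich phenoxide may attack bromine instead of carbon (reductive debromination of 7 with oxidation of the phenol), or may simply deprotonate 7 to its unreactive enolate, so that ether formation stalls. The fallback forms the same C8–O bond by carbene chemistry and sets out from 6. Regitz diazo transfer (4-acetamidobenzenesulfonyl azide, Et3N, MeCN, rt) would give ethyl 2-diazo-3-[3-methoxy-4-(pivaloyloxy)phenyl]-3-oxopropanoate F1. Dirhodium tetraacetate Rh2(OAc)4 (1 mol %) in CH2Cl2 at 40 °C would then insert the rhodium carbenoid into the O–H bond of 9, an oxonium ylide pathway that is less sensitive to the flanking methoxy groups and that the electron-poor cinnamate double bond should not intercept. This returns to the route at 10.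

3. Step 7. The β-aluminoxy ester may undergo retro-aldol cleavage of the C7–C8 bond before C9 is reduced, C8 may epimerise at the transient α-aryloxy aldehyde, or reduction of three different acyl groups may stop at mixed, partly reduced stages. The fallback stages the reduction and sets out from 11. NaBH4 (THF/EtOH, 0 °C → rt) would reduce only the C9 ester, which is activated by the α-aryloxy and β-hydroxy groups, to give ethyl (E)-3-(4-{[(1R,2R)-1,3-dihydroxy-1-[3-methoxy-4-(pivaloyloxy)phenyl]propan-2-yl]oxy}-3,5-dimethoxyphenyl)prop-2-enoate F3. On this retro-aldol-proof diol, iBu2AlH (CH2Cl2, −78 → 0 °C) would reduce the cinnamate and the pivalate, which returns to the route at 12.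

**Further compounds**

F1 | step 5 | ethyl 2-diazo-3-[3-methoxy-4-(pivaloyloxy)phenyl]-3-oxopropanoate | CCOC(=O)C(=[N+]=[N-])C(=O)c1ccc(OC(=O)C(C)(C)C)c(OC)c1
F2 | step 6 | ethyl 2-{4-[(E)-3-ethoxy-3-oxoprop-1-en-1-yl]-2,6-dimethoxyphenoxy}-3-hydroxy-3-[3-methoxy-4-(pivaloyloxy)phenyl]propanoate as the mixture of its four C7/C8 stereoisomers | COc1cc(C(O)C(C(=O)OCC)Oc2c(OC)cc(/C=C/C(=O)OCC)cc2OC)ccc1OC(=O)C(C)(C)C
F3 | step 7 | ethyl (E)-3-(4-{[(1R,2R)-1,3-dihydroxy-1-[3-methoxy-4-(pivaloyloxy)phenyl]propan-2-yl]oxy}-3,5-dimethoxyphenyl)prop-2-enoate | COc1cc([C@@H](O)[C@@H](CO)Oc2c(OC)cc(/C=C/C(=O)OCC)cc2OC)ccc1OC(=O)C(C)(C)C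
A1 | direct plan | 4-(tert-butyldimethylsilyloxy)-3-methoxybenzaldehyde | COc1cc(C=O)ccc1O[Si](C)(C)C(C)(C)C
A2 | direct plan | (S)-4-benzyl-3-(2-{4-[(E)-3-(tert-butyldimethylsilyloxy)prop-1-en-1-yl]-2,6-dimethoxyphenoxy}acetyl)oxazolidin-2-one | COc1cc(/C=C/CO[Si](C)(C)C(C)(C)C)cc(OC)c1OCC(=O)N1C(=O)OC[C@@H]1Cc1ccccc1
A3 | direct plan | (S)-4-benzyl-3-[(2S,3R)-3-[4-(tert-butyldimethylsilyloxy)-3-methoxyphenyl]-2-{4-[(E)-3-(tert-butyldimethylsilyloxy)prop-1-en-1-yl]-2,6-dimethoxyphenoxy}-3-hydroxypropanoyl]oxazolidin-2-one | COc1cc([C@@H](O)[C@@H](C(=O)N2C(=O)OC[C@@H]2Cc2ccccc2)Oc2c(OC)cc(/C=C/CO[Si](C)(C)C(C)(C)C)cc2OC)ccc1O[Si](C)(C)C(C)(C)C
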